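**Plan**

- Retrosynthesis: cut the three O–CH3 bonds, then C5–C6 of ring A in the non-chlorinated isoflavone (Claisen/Dieckmann), then the alkyl C–O bond of the inter-unit ether (phenoxide on an α-chloro ketone), then the acetyl C–C bond of the side chain and the O1–C6 bond of a 4-pyranone; the chlorinated unit is cut at ring C and at its aryl ketone bond.
- Forward: chlorine is placed on 3,5-dimethoxyphenol, then acylation and ring C closure give the chlorinated 4'-hydroxyisoflavone; a 3-aryl-4-pyranone is built from methyl acetoacetate, its 2-methyl group is acetylated and chlorinated, the two fragments are joined by O-alkylation, ring A is closed last, and the methyl ethers are removed.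
- Enabling feature: in the non-chlorinated unit, ring A bears OH at C5 and C7 and the aryloxy group at C8, next to the ring-fusion carbon C8a. This 1,3-dioxygenated pattern maps onto a CH(OAr)–CO–CH3 chain on C2 and a methyl ester on C3 of a 3-aryl-4-pyranone, so the ether carbon is bonded to the future C8a before ring A exists.
- Stereochemistry: the target has no stereocentre; the aryloxy-bearing (or chloro-bearing) carbon of the late intermediates is racemic and becomes aromatic C8 in the ring closure.

Key step: step 8

Remark on the chemistry: the β-dicarbonyl-type intermediates are drawn as keto tautomers although they should be largely enolised; this does not affect the route.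

**Route**

Step 1
Reactants: 1 3,5-dimethoxyphenol
Product: 2 2-chloro-3,5-dimethoxyphenol
Conditions: SO2Cl2 (1.0 equiv), CHCl3, 0 °C to rt; chromatography to remove the 4-chloro isomer
Reagents that add atoms: sulfuryl chloride, O=S(=O)(Cl)Cl
Why: Electrophilic aromatic chlorination of the activated phenol gives the ortho-chloro isomer as a separable product, and placing chlorine before ring construction fixes it unambiguously at the future C8 of the isoflavone.

Step 2
Reactants: 2 2-chloro-3,5-dimethoxyphenol; 3 4-hydroxyphenylacetic acid
Product: 5 8-chloro-4'-hydroxy-5,7-dimethoxyisoflavone, via deoxybenzoin 4 (not isolated)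
Conditions: BF3·OEt2 (solvent), 85 °C; then DMF, MeSO2Cl, 25 to 75 °C; aq NaOAc
Reagents that add atoms: N,N-dimethylformamide, CN(C)C=O
Why: BF3-mediated Friedel–Crafts acylation goes to the only free position ortho to the phenol OH, and Vilsmeier-type formylation of the chelated deoxybenzoin followed by cyclisation closes ring C, a one-pot isoflavone synthesis that tolerates free phenols.

Step 3
Reactants: 6 methyl acetoacetate; 7 4-methoxyphenylacetyl chloride
Product: 8 methyl 2-acetyl-4-(4-methoxyphenyl)-3-oxobutanoate
Conditions: MgCl2, pyridine, CH2Cl2, 0 °C to rt; 1 M HCl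
Reagents that add atoms: none
Why: Soft enolisation with MgCl2 and pyridine gives the magnesium chelate of the β-keto ester, which undergoes C-acylation by the acid chloride (Claisen-type acylation of a 1,3-dicarbonyl) and is protected from further acylation as the chelated triacylmethane.

Step 4
Reactants: 8 methyl 2-acetyl-4-(4-methoxyphenyl)-3-oxobutanoate
Product: 10 methyl 5-(4-methoxyphenyl)-2-methyl-4-oxo-4H-pyran-3-carboxylate, via enaminone 9 (not isolated)
Conditions: Me2NCH(OMe)2 (1.3 equiv), toluene, rt to 80 °C; then AcOH, 80 °C
Reagents that add atoms: N,N-dimethylformamide dimethyl acetal, COC(OC)N(C)C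
Why: Enaminone condensation takes place at the benzylic methylene, the most acidic carbon still free to condense, and the enol oxygen of the acetyl group then adds to the enaminone carbon and expels dimethylamine, the same condensation–cyclisation that turns 2-hydroxydeoxybenzoins into isoflavones and 2-acyl-1,3-diones into 4-pyranones.

Step 5
Reactants: 10 methyl 5-(4-methoxyphenyl)-2-methyl-4-oxo-4H-pyran-3-carboxylate
Product: 11 methyl 5-(4-methoxyphenyl)-4-oxo-2-(2-oxopropyl)-4H-pyran-3-carboxylate
Conditions: LiN(SiMe3)2 (2.2 equiv), THF, −78 °C; MeC(O)N(OMe)Me, −78 to 0 °C; aq NH4Cl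
Reagents that add atoms: N-methoxy-N-methylacetamide, CC(=O)N(C)OC
Why: The 2-methyl group is vinylogously acidic towards both the ring ketone and the ester, so lateral lithiation gives an extended enolate that is acylated at its γ-carbon (vinylogous Claisen acylation), and the Weinreb amide holds the product as a tetrahedral chelate until the quench so that neither over-acylation nor premature ring closure can follow.

Step 6
Reactants: 11 methyl 5-(4-methoxyphenyl)-4-oxo-2-(2-oxopropyl)-4H-pyran-3-carboxylate
Product: 12 methyl 2-(1-chloro-2-oxopropyl)-5-(4-methoxyphenyl)-4-oxo-4H-pyran-3-carboxylate (racemic)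
Conditions: SO2Cl2 (1.05 equiv), CH2Cl2, 0 °C
Reagents that add atoms: sulfuryl chloride, O=S(=O)(Cl)Cl
Why: α-Chlorination of an active methylene with SO2Cl2 selects the carbon flanked by the ketone and the pyranone because it enolises most readily, as with acetoacetates and arylacetones; the new centre forms as a racemate, which is immaterial because it is aromatised later.

Step 7
Reactants: 12 methyl 2-(1-chloro-2-oxopropyl)-5-(4-methoxyphenyl)-4-oxo-4H-pyran-3-carboxylate; 5 8-chloro-4'-hydroxy-5,7-dimethoxyisoflavone
Product: 13 methyl 2-{1-[4-(8-chloro-5,7-dimethoxy-4-oxo-4H-chromen-3-yl)phenoxy]-2-oxopropyl}-5-(4-methoxyphenyl)-4-oxo-4H-pyran-3-carboxylate (racemic)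
Conditions: K2CO3 (1.5 equiv), DMF, rt to 40 °C
Reagents that add atoms: none
Why: Williamson-type SN2 displacement of an α-chloro ketone by a phenoxide, the reaction by which phenols and 2-chloroacetoacetates give 2-aryloxyacetoacetates, makes the hindered ether as an alkyl–O bond so that no aryl C–O coupling is needed; the centre is racemic and no control is required.

Step 8
Reactants: 13 methyl 2-{1-[4-(8-chloro-5,7-dimethoxy-4-oxo-4H-chromen-3-yl)phenoxy]-2-oxopropyl}-5-(4-methoxyphenyl)-4-oxo-4H-pyran-3-carboxylate
Product: 15 8-[4-(8-chloro-5,7-dimethoxy-4-oxo-4H-chromen-3-yl)phenoxy]-5,7-dihydroxy-3-(4-methoxyphenyl)-4H-chromen-4-one, via trione tautomer 14 (not isolated)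
Conditions: LiN(iPr)2 (3.5 equiv), THF, −78 to 0 °C; 1 M HCl
Reagents that add atoms: none
Why: Proposed new method: LiN(iPr)2 removes first the acidic C–H between the ketone and the pyranone and then a methyl proton, and the terminal carbon of this 1,3-dianion adds to the neighbouring ester carbonyl in a Dieckmann-type Claisen acyl substitution that forms C5–C6, expels methoxide and gives trione 14, whose enolisation to the resorcinol ring is irreversible and drives the sequence. The closest known reactions are the base-induced cyclisation of 2-acetonylbenzoates to naphthalene-1,3-diols and the Claisen aromatisation of β-polycarbonyl polyanions, neither of which has been run with a 4-pyranone-3-carboxylate as the acceptor. The carbocycle (ring A) closes in a 6-(enolendo)-exo-trig mode onto the ester carbon, with the cis-fixed C2=C3 bond of the pyranone holding nucleophile and electrophile in an ortho relationship. No stereocentre is created, and the racemic aryloxy-bearing carbon becomes the sp2 carbon C8. The step needs chemoselectivity for C-acylation at the ester over attack on the ring carbonyl, over O-acylation and over conjugate opening of either pyranone ring: the ring carbonyl could only be reached through a bridged bicycle with a bridgehead alkene, the central enolate carbon cannot cyclise for reasons of ring size so only the methyl terminus reacts, and a hindered amide base at low temperature does not add to C2 of the 4-pyranone or the isoflavone. The position of the ether is not at stake because the aryloxy carbon is bonded to the future C8a from the outset.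

Step 9
Reactants: 15 8-[4-(8-chloro-5,7-dimethoxy-4-oxo-4H-chromen-3-yl)phenoxy]-5,7-dihydroxy-3-(4-methoxyphenyl)-4H-chromen-4-one
Product: 16 8-chloro-3-{4-[(5,7-dihydroxy-3-(4-hydroxyphenyl)-4-oxo-4H-chromen-8-yl)oxy]phenyl}-5,7-dihydroxy-4H-chromen-4-one (bisoflavolin I)
Conditions: BBr3 (10 equiv), CH2Cl2, −78 °C to rt; MeOH, then water
Reagents that add atoms: none
Why: BBr3 cleaves aryl methyl ethers by Lewis-acid complexation and SN2 attack of bromide on the methyl group, a standard global demethylation of methoxyisoflavones that should leave the diaryl ether, the aryl chloride and both chromone rings intact.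

**Compound list**

1 | 3,5-dimethoxyphenol | COc1cc(O)cc(OC)c1 | starting material
2 | 2-chloro-3,5-dimethoxyphenol | COc1cc(O)c(Cl)c(OC)c1 | intermediate
3 | 4-hydroxyphenylacetic acid | OC(=O)Cc1ccc(O)cc1 | starting material
4 | 1-(3-chloro-2-hydroxy-4,6-dimethoxyphenyl)-2-(4-hydroxyphenyl)ethan-1-one (deoxybenzoin, formed in the flask, not isolated) | COc1cc(OC)c(C(=O)Cc2ccc(O)cc2)c(O)c1Cl | intermediate
5 | 8-chloro-4'-hydroxy-5,7-dimethoxyisoflavone [8-chloro-3-(4-hydroxyphenyl)-5,7-dimethoxy-4H-chromen-4-one] | COc1cc(OC)c2c(=O)c(-c3ccc(O)cc3)coc2c1Cl | intermediate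
6 | methyl acetoacetate | CC(=O)CC(=O)OC | starting material
7 | 4-methoxyphenylacetyl chloride | COc1ccc(CC(Cl)=O)cc1 | starting material
8 | methyl 2-acetyl-4-(4-methoxyphenyl)-3-oxobutanoate | COC(=O)C(C(C)=O)C(=O)Cc1ccc(OC)cc1 | intermediate
9 | methyl 2-acetyl-5-(dimethylamino)-4-(4-methoxyphenyl)-3-oxopent-4-enoate (enaminone, double-bond geometry not defined, formed in the flask, not isolated) | COC(=O)C(C(C)=O)C(=O)C(=CN(C)C)c1ccc(OC)cc1 | intermediate
10 | methyl 5-(4-methoxyphenyl)-2-methyl-4-oxo-4H-pyran-3-carboxylate | COC(=O)c1c(C)occ(-c2ccc(OC)cc2)c1=O | intermediate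
11 | methyl 5-(4-methoxyphenyl)-4-oxo-2-(2-oxopropyl)-4H-pyran-3-carboxylate | COC(=O)c1c(CC(C)=O)occ(-c2ccc(OC)cc2)c1=O | intermediate
12 | methyl 2-(1-chloro-2-oxopropyl)-5-(4-methoxyphenyl)-4-oxo-4H-pyran-3-carboxylate (racemic) | COC(=O)c1c(C(Cl)C(C)=O)occ(-c2ccc(OC)cc2)c1=O | intermediate
13 | methyl 2-{1-[4-(8-chloro-5,7-dimethoxy-4-oxo-4H-chromen-3-yl)phenoxy]-2-oxopropyl}-5-(4-methoxyphenyl)-4-oxo-4H-pyran-3-carboxylate (racemic) | COC(=O)c1c(C(Oc2ccc(-c3coc4c(Cl)c(OC)cc(OC)c4c3=O)cc2)C(C)=O)occ(-c2ccc(OC)cc2)c1=O | intermediate
14 | 8-[4-(8-chloro-5,7-dimethoxy-4-oxo-4H-chromen-3-yl)phenoxy]-3-(4-methoxyphenyl)-6H-chromene-4,5,7(8H)-trione (racemic keto tautomer, formed in the flask, not isolated) | COc1ccc(cc1)-c1coc2C(Oc3ccc(cc3)-c3coc4c(Cl)c(OC)cc(OC)c4c3=O)C(=O)CC(=O)c2c1=O | intermediate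
15 | 8-[4-(8-chloro-5,7-dimethoxy-4-oxo-4H-chromen-3-yl)phenoxy]-5,7-dihydroxy-3-(4-methoxyphenyl)-4H-chromen-4-one | O=c1c(-c2ccc(OC)cc2)coc2c(Oc3ccc(-c4coc5c(Cl)c(OC)cc(OC)c5c4=O)cc3)c(O)cc(O)c12 | intermediate
16 | bisoflavolin I, 8-chloro-3-{4-[(5,7-dihydroxy-3-(4-hydroxyphenyl)-4-oxo-4H-chromen-8-yl)oxy]phenyl}-5,7-dihydroxy-4H-chromen-4-one (achiral) | O=c1c(-c2ccc(Oc3c(O)cc(O)c4c(=O)c(-c5ccc(O)cc5)coc34)cc2)coc2c(Cl)c(O)cc(O)c12 | target

**Step count**

Total: 9 steps. Longest linear sequence: 7 steps (steps 3 to 9, from methyl acetoacetate); the chlorinated isoflavone branch (steps 1 and 2) joins at step 7.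

**Steps most likely to fail, with fallbacks**

Step 8 (carries the label "Proposed new method:"). What may go wrong: the second deprotonation may stay incomplete so that the monoanion simply returns on quench, the enolate oxygen may acylate in place of the methyl terminus (enol lactone formation), or amide or liberated methoxide may add to C2 of a pyranone ring and open it. The fallback gives up the late ring construction and makes the diaryl ether by known copper-mediated aryl C–O coupling of two finished isoflavones. It sets out from 5 and comes back to the route at 16. Commercial 4',5,7-trimethoxyisoflavone F1 would be iodinated at its most activated position C8 with N-iodosuccinimide and CF3CO2H in MeCN to give 8-iodo-4',5,7-trimethoxyisoflavone F2. Ullmann-type coupling of F2 with phenol 5 (CuI, picolinic acid, K3PO4, DMSO, 90 °C, conditions developed for doubly ortho-substituted partners) would give the pentamethyl ether of the target F3. BBr3 in CH2Cl2 would then cleave all five methyl ethers and deliver 16 directly.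

Step 7. What may go wrong: deprotonation of the acidic C–H of the chloride may outrun substitution, or the phenoxide may attack the acetyl carbonyl (retro-Claisen deacetylation) or the chlorine atom (reduction of the chloride and chlorination of the phenol). The fallback forms the same C–O bond by carbenoid O–H insertion instead of displacement. It sets out from 11 and comes back at 13. Regitz diazo transfer to 11 (4-acetamidobenzenesulfonyl azide, Et3N, MeCN) would give methyl 2-(1-diazo-2-oxopropyl)-5-(4-methoxyphenyl)-4-oxo-4H-pyran-3-carboxylate F4. Slow addition of F4 to phenol 5 and catalytic Rh2(OAc)4 in CH2Cl2 at reflux would insert the carbenoid into the phenolic O–H bond and give 13.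

Step 4. What may go wrong: condensation at the acetyl methyl in place of the benzylic methylene, O-methylation of the acidic enol by the acetal, or amine-induced deacylation of the triacylmethane. The fallback builds the pyranone first and brings in the aryl group by cross-coupling. It sets out from 6 and comes back at 10. C-acylation of 6 with (E)-3-ethoxyacryloyl chloride (MgCl2, pyridine, CH2Cl2) would give methyl (4E)-2-acetyl-5-ethoxy-3-oxopent-4-enoate F5, which on treatment with CF3CO2H would cyclise with loss of ethanol to methyl 2-methyl-4-oxo-4H-pyran-3-carboxylate F6. Bromination at C5 (Br2, CH2Cl2, then Et3N) would give methyl 5-bromo-2-methyl-4-oxo-4H-pyran-3-carboxylate F7. Suzuki–Miyaura coupling of F7 with 4-methoxyphenylboronic acid (Pd(PPh3)4, K3PO4, toluene, 90 °C) would give 10.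

**Further compounds**

F1 | step 8 | 4',5,7-trimethoxyisoflavone | COc1ccc(-c2coc3cc(OC)cc(OC)c3c2=O)cc1
F2 | step 8 | 8-iodo-4',5,7-trimethoxyisoflavone | COc1ccc(-c2coc3c(I)c(OC)cc(OC)c3c2=O)cc1
F3 | step 8 | 8-[4-(8-chloro-5,7-dimethoxy-4-oxo-4H-chromen-3-yl)phenoxy]-5,7-dimethoxy-3-(4-methoxyphenyl)-4H-chromen-4-one | COc1ccc(-c2coc3c(Oc4ccc(-c5coc6c(Cl)c(OC)cc(OC)c6c5=O)cc4)c(OC)cc(OC)c3c2=O)cc1
F4 | step 7 | methyl 2-(1-diazo-2-oxopropyl)-5-(4-methoxyphenyl)-4-oxo-4H-pyran-3-carboxylate | COC(=O)c1c(C(=[N+]=[N-])C(C)=O)occ(-c2ccc(OC)cc2)c1=O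
F5 | step 4 | methyl (4E)-2-acetyl-5-ethoxy-3-oxopent-4-enoate | CCO/C=C/C(=O)C(C(C)=O)C(=O)OC
F6 | step 4 | methyl 2-methyl-4-oxo-4H-pyran-3-carboxylate | COC(=O)c1c(C)occc1=O
F7 | step 4 | methyl 5-bromo-2-methyl-4-oxo-4H-pyran-3-carboxylate | COC(=O)c1c(C)occ(Br)c1=O
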